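(The constants were chosen freely, and the outcome is calculated.)

Start from 0.0276 M, the level concentration: the [protic impurity] at which the impurity and the catalyst, with all of it free, take up starting material equally fast.

starting material 0.10 M; protic impurity 0.0200 M; free catalyst 2 mol%; time 2.5 h

    starting material + protic impurity → quenched substrate (k1 = 5.0 /M/min)
    catalyst intermediate A → catalyst intermediate B (k2 = 24 /min)
    starting material + free catalyst → catalyst intermediate A (k3 = 69 /M/min)
    catalyst intermediate B → free catalyst + product (k4 = 20 /min)

- at 2.5 h, what has stopped the reaction, if anything has (all of the starting material has reacted / no working catalyst is left / forward and back rates have come level / it is still moving)
- the product standing at 2.5 h, as a percentage of the starting material charged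

Build the flask one process at a time and follow the fraction left. With the catalytic cycle alone, free catalyst captures starting material with a half-life of 5.02 min, and the run lasts 29.9 such half-lives. The catalyst also comes back with each product, so you expect the starting material to be used up and the product to head for 100%.

Now add the quench, with [protic impurity] held at its charge. Both uptakes are first order in starting material, so [starting material] cancels from their ratio, which is the selectivity factor 1.38, and the product share falls to 58.0%.

Then let the impurity run down. The logarithm of its fraction left falls by the product made divided by the level concentration, and with about 0.0800 M of product that leaves 5.51% of the impurity. My reckoning therefore gives product 81.1%.

Last come the two intermediates, which at the start leave a free share of 61.3% of the catalyst, so the working level concentration is lower early on and the quench gains. The impurity can still quench no more than its own charge, so the product stays above 80.0%.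

The forecast says all of the starting material has reacted and gives 80.5%, lower than my figure, on this ground: “The impurity competes about evenly at the start but is nearly all used by the end”.

The flask gives all of the starting material has reacted, with product at 80.5%. At 2.50 h this flask holds 2.40% of its protic impurity, against the 5.51% reckoned from the level concentration. Raising the free catalyst to 8 mol% raises the level concentration to 0.110 M, and the same reckoning, with the product made there taken consistently as 0.0889 M, then leaves 44.7% of the impurity and gives product 88.9%. That 8 mol% flask reads 87.2% of product at 2.50 h, with 36% of its protic impurity left.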